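The data were computed for an exercise, noise included.

Start from what is left: at 40.0 min your flask, the midnight run, still holds 69.5% of its X, and over the last 10.0 min that figure fell by 1.6 percentage points, so it looks close to stopping. L stands at 1.4%, and the rest of what has gone is read as E, formed from X and D in what looks like a pre-equilibrium.

| flask | X | D | remark | time |
|---|---|---|---|---|
| midnight | 0.050 M | 0.090 M | the very flask that is asked about, followed so far |  |
| noon | 0.075 M | 0.090 M | run made earlier |  |
| flask | 0.050 M | 0.0900 M |  | 3.0 h |

| run | time / min | X / % | L / % |
|---|---|---|---|
| midnight | 2.50 | 94.6 | 0.2 |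
| midnight | 8.00 | 86.1 | 0 |
| midnight | 12.0 | 81.6 | 0 |
| midnight | 20.0 | 75.2 | 0.2 |
| midnight | 30.0 | 71.1 | 0.5 |
| midnight | 40.0 | 69.5 | 1.4 |
| noon | 8.00 | 85.8 | 0.3 |
| noon | 25.0 | 74.6 | 0.7 |
| noon | 40.0 | 70.9 | 0.1 |
| noon | 60.0 | 69.4 | 2.1 |
| noon | 90.0 | 66.8 | 3.5 |
| noon | 120 | 65.9 | 5.8 |

(readings scatter by 0.3 percentage points)

- the state of affairs at 3.0 h: stopped, and by what, or still going (forward and back rates have come level / all of X has reacted / it is still moving / D has run out first)
- how much of the X has reacted by 3.0 h
- how much L there is at 3.0 h, in percent of the X charged
- how much E there is at 3.0 h, in percent of the X charged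

- what was read earlier has a scatter of 0.3 percentage points, one standard deviation
- the reaction counts as stopped when no species that holds the X changes by six tenths of a point or more over the second half of the time
- what has gone from X into another species counts as reacted, even if it can come back

Now turn the question round. To count as stopped at 3.0 h, each species that holds the X would have to change by less than 0.6 points over the second half, which lasts 1.50 h, so test L. The noon run can stand in for your flask, since in percent of charge its X at 8.00 min matches yours, 85.8% against 86.1%. Its L readings rose by 2.3 points between 90.0 min and 120 min, and that pace, if held over the second half, gives 6.9 points. Take the common logarithm of that gain over the limit, 1.06, and call it the stop margin. Zero marks the edge of stopping, so the pace of L would have to be lower by a factor of 11.5. The scatter of those two readings shifts the margin by about 0.0735, so I expect your flask to be still moving.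

The forecast says it is still moving, with 38% reacted (35.5% to 41%), L at 10.5% (8.5% to 14%) and E at 27.5% (25% to 29.5%), for “L is still rising by several points over the second half”.

At 3.0 h the flask gives: it is still moving, with 38.5% reacted, L at 9.34% and E at 24.6%.

    X + D ⇌ E (K = 5.38 /M, k = 0.00417 /M/s)
    X → Z (k = 1.89 × 10⁻⁵ /s)
    D + Z → L (k = 0.00393 /M/s)
    L ⇌ Q (K = 2.62, k = 1.22 × 10⁻⁵ /s)

L went from 3.74% to 9.34% over the second half, so the margin on this flask is 0.970. A second flask of the same charge, left until 80 min, holds 3.15% of L; taken from the scattered midnight reading of 1.4% at 40.0 min, its second half gives a margin of 0.465, which is above zero. In your flask, X has a half-life of 0.55 h by the forward rate alone of its turning into E at 0.121 h, shorter than the 3.0 h. L has a half-life of 16 h by the forward rate alone of its turning into Q, longer than the 3.0 h, and Q stands at 0.520%.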